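**Plan**

- Retrosynthesis: the three phenolic MOM ethers come off first, then ring C is cut at C3–C4. The C4 ketone beside the C3 tertiary carbinol is an acyloin inside the pyranone ring, with C4 on ring A (C4a) and C3 carrying ring B and the O1–C2H2 link back to C8a. The bond therefore unravels to an aromatic aldehyde (C4) and an aryl ketone (C3) held six atoms apart.
- Next cuts: the O1–C2 ether (ring A phenol plus ring B phenacyl bromide), then the two prenyl C–C bonds (ring A C6 by para-Claisen–Cope from an O-prenyl ether; ring B C3' by phenoxide C-alkylation).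
- Forward: the ring A aldehyde (3 steps) and the ring B bromoketone (4 steps) are made apart and joined through O1–C2. Ring C is closed last by a carbene-catalysed crossed benzoin reaction, and the MOM helpers are then removed.
- Stereochemistry: the only stereocentre (C3, R) arises in the ring closure under control of a chiral aminoindanol-derived triazolylidene; being quaternary, it cannot be lost afterwards.

Key step: step 9

Assumption: the (5aR,10bS) triazolium salt (cation Fc1c(F)c(F)c(F)c(F)c1-[n+]1cn2c(n1)CO[C@@H]1Cc3ccccc3[C@@H]12, from (1S,2R)-cis-1-amino-2-indanol) is taken to deliver the (R)-carbinol. The sense of induction has not been derived from a model here and is to be checked on the first run; the (5aS,10bR) salt is used instead if it is reversed.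

**Route**

Step 1
Reactants: 1 2,4,6-trihydroxybenzaldehyde
Product: 2 2-hydroxy-4,6-bis(methoxymethoxy)benzaldehyde
Conditions: MOMCl (2.1 equiv), K2CO3, acetone, 0 °C to rt
Reagents that add atoms: chloromethyl methyl ether (MOMCl), COCCl
Why: Williamson-type acetalisation of the phenoxides: the para hydroxyl and one of the two equivalent ortho hydroxyls react, while the last ortho hydroxyl, chelated to the formyl oxygen, is too weakly nucleophilic under carbonate conditions, so the symmetric triol should stop at the mono-phenol.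

Step 2
Reactants: 2 2-hydroxy-4,6-bis(methoxymethoxy)benzaldehyde; 3 prenyl bromide (1-bromo-3-methylbut-2-ene)
Product: 4 2,4-bis(methoxymethoxy)-6-[(3-methylbut-2-en-1-yl)oxy]benzaldehyde
Conditions: K2CO3, DMF, rt
Reagents that add atoms: none
Why: Williamson etherification of the only free phenol; DMF breaks the intramolecular hydrogen bond and the allylic bromide is taken at oxygen.

Step 3
Reactants: 4 2,4-bis(methoxymethoxy)-6-[(3-methylbut-2-en-1-yl)oxy]benzaldehyde
Product: 7 6-hydroxy-2,4-bis(methoxymethoxy)-3-(3-methylbut-2-en-1-yl)benzaldehyde, via ortho-dienone 5 (not isolated), via para-dienone 6 (not isolated)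
Conditions: PhNEt2, 200 °C, sealed tube, argon
Reagents that add atoms: none
Why: Aromatic para-Claisen–Cope rearrangement: the [3,3] shift onto the free ortho carbon gives the congested 1,1-dimethylallyl dienone 5, a second [3,3] (Cope) shift carries the group, restored to a normal prenyl, to the single para carbon between the two MOM ethers (6), and enolisation gives the chelated phenol, as precedented for the corresponding acetophenone.

Step 4
Reactants: 8 1-(2,4-dihydroxyphenyl)ethan-1-one; 3 prenyl bromide
Product: 9 1-[2,4-dihydroxy-3-(3-methylbut-2-en-1-yl)phenyl]ethan-1-one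
Conditions: KOH (10% aq.), 0 °C to rt
Reagents that add atoms: none
Why: Phenoxide C-alkylation in water: the resorcinolate oxygens are hydrogen-bonded to the solvent, so the allylic bromide is taken at carbon, mainly at C3 between the two oxygens; O-prenyl and 5-prenyl isomers are the expected by-products and are removed by chromatography.

Step 5
Reactants: 9 1-[2,4-dihydroxy-3-(3-methylbut-2-en-1-yl)phenyl]ethan-1-one
Product: 10 1-[2-hydroxy-4-(methoxymethoxy)-3-(3-methylbut-2-en-1-yl)phenyl]ethan-1-one
Conditions: MOMCl (1.1 equiv), K2CO3, acetone, 0 °C to rt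
Reagents that add atoms: chloromethyl methyl ether (MOMCl), COCCl
Why: Selective Williamson-type acetalisation: the 2-hydroxyl is chelated to the acetyl group and crowded by the prenyl group, so only the 4-hydroxyl should react.

Step 6
Reactants: 10 1-[2-hydroxy-4-(methoxymethoxy)-3-(3-methylbut-2-en-1-yl)phenyl]ethan-1-one
Product: 11 1-[2-methoxy-4-(methoxymethoxy)-3-(3-methylbut-2-en-1-yl)phenyl]ethan-1-one
Conditions: MeI, K2CO3, DMF, 40 °C
Reagents that add atoms: iodomethane, CI
Why: Williamson methylation of the remaining chelated phenol, which needs the polar solvent and mild heating; no other site is acidic enough to compete under carbonate.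

Step 7
Reactants: 11 1-[2-methoxy-4-(methoxymethoxy)-3-(3-methylbut-2-en-1-yl)phenyl]ethan-1-one
Product: 13 2-bromo-1-[2-methoxy-4-(methoxymethoxy)-3-(3-methylbut-2-en-1-yl)phenyl]ethan-1-one, via silyl enol ether 12 (not isolated)
Conditions: LiN(SiMe3)2, Me3SiCl, THF, −78 °C; then NBS, −78 to 0 °C
Reagents that add atoms: N-bromosuccinimide, O=C1CCC(=O)N1Br
Why: α-Bromination via a silyl enol ether: kinetic enolisation of the methyl ketone and O-silylation give 12, whose electron-rich double bond should take bromine from NBS far faster than the trisubstituted prenyl alkene.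

Step 8
Reactants: 7 6-hydroxy-2,4-bis(methoxymethoxy)-3-(3-methylbut-2-en-1-yl)benzaldehyde; 13 2-bromo-1-[2-methoxy-4-(methoxymethoxy)-3-(3-methylbut-2-en-1-yl)phenyl]ethan-1-one
Product: 14 6-{2-[2-methoxy-4-(methoxymethoxy)-3-(3-methylbut-2-en-1-yl)phenyl]-2-oxoethoxy}-2,4-bis(methoxymethoxy)-3-(3-methylbut-2-en-1-yl)benzaldehyde
Conditions: K2CO3, acetone, rt
Reagents that add atoms: none
Why: Williamson etherification of the chelated phenol with the reactive phenacyl bromide; carbonate at room temperature is chosen so that the product does not go on to Rap–Stoermer aldol condensation, which the aldehyde flanked by two ortho oxygens also resists.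

Step 9
Reactants: 14 6-{2-[2-methoxy-4-(methoxymethoxy)-3-(3-methylbut-2-en-1-yl)phenyl]-2-oxoethoxy}-2,4-bis(methoxymethoxy)-3-(3-methylbut-2-en-1-yl)benzaldehyde
Product: 17 (3R)-3-hydroxy-3-[2-methoxy-4-(methoxymethoxy)-3-(3-methylbut-2-en-1-yl)phenyl]-5,7-bis(methoxymethoxy)-6-(3-methylbut-2-en-1-yl)-2,3-dihydro-4H-chromen-4-one, via Breslow enaminol 15 (not isolated), via azolium alkoxide 16 (not isolated)
Conditions: (5aR,10bS)-2-(pentafluorophenyl)-5a,10b-dihydro-4H,6H-indeno[2,1-b][1,2,4]triazolo[4,3-d][1,4]oxazin-2-ium tetrafluoroborate (15 mol %), Et3N (15 mol %), toluene, rt, argon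
Reagents that add atoms: none
Why: The triazolylidene freed from the salt by Et3N adds to the formyl carbon of 14 and proton transfer gives the Breslow enaminol 15, an acyl anion equivalent at the future C4; its nucleophilic carbon attacks the tethered aryl ketone carbon (future C3) while the enol O–H passes to the ketone oxygen, and the azolium alkoxide 16 then expels the carbene to leave the C4 ketone. The closest known reaction type is the carbene-catalysed enantioselective intramolecular crossed aldehyde–ketone benzoin cyclisation of 2-(2-oxo-2-arylethoxy)benzaldehydes to 3-aryl-3-hydroxychroman-4-ones. Ring C closes in the 6-exo-trig mode, C4 adding to the carbonyl whose oxygen stays outside the new ring. The new stereocentre C3 is set by the catalyst: the cis-fused indane of the aminoindanol backbone walls off one face of the planar enaminol, and the O–H···O=C hydrogen bond together with the two-atom O1–C2 tether fixes which prochiral face of the ketone meets the open face, which should give the (R)-carbinol. The step needs the crossed sense and chemoselection over base-mediated aldol (Rap–Stoermer) closure to a benzofuran: only the aldehyde has the C–H needed to become the acyl donor, the aldehyde between two ortho oxygens is a poor aldol acceptor, and a weak amine base with the acidic N-C6F5 azolium keeps the enolate concentration low. The product is a quaternary α-ketol with no hydrogen on C3, so it cannot epimerise by enolisation.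

Step 10
Reactants: 17 (3R)-3-hydroxy-3-[2-methoxy-4-(methoxymethoxy)-3-(3-methylbut-2-en-1-yl)phenyl]-5,7-bis(methoxymethoxy)-6-(3-methylbut-2-en-1-yl)-2,3-dihydro-4H-chromen-4-one
Product: 18 (3R)-3,5,7-trihydroxy-3-[4-hydroxy-2-methoxy-3-(3-methylbut-2-en-1-yl)phenyl]-6-(3-methylbut-2-en-1-yl)-2,3-dihydro-4H-chromen-4-one
Conditions: HCl (about 1 M) in MeOH, THF co-solvent, rt
Reagents that add atoms: none
Why: Acid-catalysed transacetalisation of the three aryl MOM ethers to methanol; at room temperature the prenyl groups should not cyclise onto the neighbouring phenols, and the C3 carbinol, whose ionisation would put a cation next to the C4 carbonyl, should stay intact with its configuration.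

**Compound list**

1 | 2,4,6-trihydroxybenzaldehyde | O=Cc1c(O)cc(O)cc1O | starting material
2 | 2-hydroxy-4,6-bis(methoxymethoxy)benzaldehyde | O=Cc1c(O)cc(OCOC)cc1OCOC | intermediate
3 | prenyl bromide (1-bromo-3-methylbut-2-ene) | CC(C)=CCBr | starting material
4 | 2,4-bis(methoxymethoxy)-6-[(3-methylbut-2-en-1-yl)oxy]benzaldehyde | O=Cc1c(OCC=C(C)C)cc(OCOC)cc1OCOC | intermediate
5 | ortho-dienone, 2,4-bis(methoxymethoxy)-5-(2-methylbut-3-en-2-yl)-6-oxocyclohexa-1,3-diene-1-carbaldehyde (racemic, not isolated) | O=CC1=C(OCOC)C=C(OCOC)C(C(C)(C)C=C)C1=O | intermediate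
6 | para-dienone, 2,4-bis(methoxymethoxy)-3-(3-methylbut-2-en-1-yl)-6-oxocyclohexa-1,4-diene-1-carbaldehyde (racemic, not isolated) | O=CC1=C(OCOC)C(CC=C(C)C)C(OCOC)=CC1=O | intermediate
7 | 6-hydroxy-2,4-bis(methoxymethoxy)-3-(3-methylbut-2-en-1-yl)benzaldehyde | O=Cc1c(O)cc(OCOC)c(CC=C(C)C)c1OCOC | intermediate
8 | 1-(2,4-dihydroxyphenyl)ethan-1-one | CC(=O)c1ccc(O)cc1O | starting material
9 | 1-[2,4-dihydroxy-3-(3-methylbut-2-en-1-yl)phenyl]ethan-1-one | CC(=O)c1ccc(O)c(CC=C(C)C)c1O | intermediate
10 | 1-[2-hydroxy-4-(methoxymethoxy)-3-(3-methylbut-2-en-1-yl)phenyl]ethan-1-one | CC(=O)c1ccc(OCOC)c(CC=C(C)C)c1O | intermediate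
11 | 1-[2-methoxy-4-(methoxymethoxy)-3-(3-methylbut-2-en-1-yl)phenyl]ethan-1-one | CC(=O)c1ccc(OCOC)c(CC=C(C)C)c1OC | intermediate
12 | silyl enol ether, ({1-[2-methoxy-4-(methoxymethoxy)-3-(3-methylbut-2-en-1-yl)phenyl]ethenyl}oxy)trimethylsilane (not isolated) | C=C(O[Si](C)(C)C)c1ccc(OCOC)c(CC=C(C)C)c1OC | intermediate
13 | 2-bromo-1-[2-methoxy-4-(methoxymethoxy)-3-(3-methylbut-2-en-1-yl)phenyl]ethan-1-one | O=C(CBr)c1ccc(OCOC)c(CC=C(C)C)c1OC | intermediate
14 | 6-{2-[2-methoxy-4-(methoxymethoxy)-3-(3-methylbut-2-en-1-yl)phenyl]-2-oxoethoxy}-2,4-bis(methoxymethoxy)-3-(3-methylbut-2-en-1-yl)benzaldehyde | O=Cc1c(OCC(=O)c2ccc(OCOC)c(CC=C(C)C)c2OC)cc(OCOC)c(CC=C(C)C)c1OCOC | intermediate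
15 | Breslow enaminol: the formyl carbon of 14 bonded as C(OH)= to the carbene carbon of the (5aR,10bS) triazolylidene; alkene geometry not defined (not isolated) | OC(=C1N(c2c(F)c(F)c(F)c(F)c2F)N=C3CO[C@@H]4Cc5ccccc5[C@@H]4N13)c6c(OCC(=O)c7ccc(OCOC)c(CC=C(C)C)c7OC)cc(OCOC)c(CC=C(C)C)c6OCOC | intermediate
16 | azolium alkoxide: ring-closed adduct with the triazolium still on C4 (alkoxide, configuration not defined) and the (3R) carbinol formed (not isolated) | [O-]C1(c2n(-c3c(F)c(F)c(F)c(F)c3F)nc4CO[C@@H]5Cc6ccccc6[C@@H]5[n+]24)c7c(OC[C@]1(O)c8ccc(OCOC)c(CC=C(C)C)c8OC)cc(OCOC)c(CC=C(C)C)c7OCOC | intermediate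
17 | (3R)-3-hydroxy-3-[2-methoxy-4-(methoxymethoxy)-3-(3-methylbut-2-en-1-yl)phenyl]-5,7-bis(methoxymethoxy)-6-(3-methylbut-2-en-1-yl)-2,3-dihydro-4H-chromen-4-one | COc1c([C@@]2(O)COc3cc(OCOC)c(CC=C(C)C)c(OCOC)c3C2=O)ccc(OCOC)c1CC=C(C)C | intermediate
18 | (3R)-3,5,7-trihydroxy-3-[4-hydroxy-2-methoxy-3-(3-methylbut-2-en-1-yl)phenyl]-6-(3-methylbut-2-en-1-yl)-2,3-dihydro-4H-chromen-4-one | COc1c([C@@]2(O)COc3cc(O)c(CC=C(C)C)c(O)c3C2=O)ccc(O)c1CC=C(C)C | target

**Step count and risks**

Total steps: 10. Longest linear sequence: 7 (steps 4, 5, 6, 7, 8, 9, 10 from compound 8).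

Steps most likely to fail:

1. Step 9. The carbene may fail to add to the doubly ortho-substituted, electron-rich aldehyde, base-mediated aldol condensation may outrun catalysis, or face selection on the hindered aryl ketone may be poor. Fallback, from 14 back to 17: catalyst control of the stereocentre is given up. Ring C is closed with the small achiral carbene from 3-benzyl-5-(2-hydroxyethyl)-4-methylthiazolium chloride and an amine base (t-BuOH–THF, 40 °C), the known racemic aldehyde–ketone benzoin cyclisation, to give the racemic ketol F1. F1 is then resolved by preparative chromatography on a chiral stationary phase (amylose carbamate, CO2–alcohol) to return 17, and the (3S)-enantiomer is set aside.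

2. Step 3. The first [3,3] shift may end by enolisation to the ortho 1,1-dimethylallyl phenol instead of passing on to the para carbon, or the aldehyde may degrade at 200 °C. Fallback, from 2 back to 7: the prenyl group is put in by directed metalation instead of a sigmatropic shift. Compound 2 is silylated (i-Pr3SiCl, imidazole, DMF) to the silyl ether F2, and its aldehyde is masked without acid by condensation with N,N'-dimethylethane-1,2-diamine (toluene, MgSO4, 80 °C) to the imidazolidine F3. n-BuLi (THF, 0 °C) removes the proton between the two MOM ethers, the doubly activated site, to give the aryllithium F4; CuBr·SMe2 and 3 then give the prenylated imidazolidine F5. Aqueous NH4Cl work-up hydrolyses the aminal to the aldehyde F6, and Bu4NF (THF, 0 °C) frees the phenol to give 7.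

3. Step 10. Protic acid may cyclise a prenyl group onto a neighbouring phenol or ionise and dehydrate the benzylic tertiary carbinol. Fallback, from 17 to 18: protic solvolysis is replaced by a protecting-group exchange followed by fluoride. Me3SiOTf with 2,2'-bipyridyl (CH2Cl2, 0 °C to rt) turns the three aryl MOM ethers into trimethylsilyl ethers and silylates the carbinol, giving the tetrakis(trimethylsilyl) ether F7. Bu4NF buffered with AcOH (THF, 0 °C) then gives 18.

**Further compounds**

F1 | step 9 | racemic 3-hydroxy-3-[2-methoxy-4-(methoxymethoxy)-3-(3-methylbut-2-en-1-yl)phenyl]-5,7-bis(methoxymethoxy)-6-(3-methylbut-2-en-1-yl)-2,3-dihydro-4H-chromen-4-one | COc1c(C2(O)COc3cc(OCOC)c(CC=C(C)C)c(OCOC)c3C2=O)ccc(OCOC)c1CC=C(C)C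
F2 | step 3 | 2,4-bis(methoxymethoxy)-6-[(triisopropylsilyl)oxy]benzaldehyde | O=Cc1c(O[Si](C(C)C)(C(C)C)C(C)C)cc(OCOC)cc1OCOC
F3 | step 3 | 2-{2,4-bis(methoxymethoxy)-6-[(triisopropylsilyl)oxy]phenyl}-1,3-dimethylimidazolidine | CN1CCN(C)C1c1c(O[Si](C(C)C)(C(C)C)C(C)C)cc(OCOC)cc1OCOC
F4 | step 3 | aryllithium of F3, lithiated between the two MOM ethers | [Li]c1c(OCOC)cc(O[Si](C(C)C)(C(C)C)C(C)C)c(C2N(C)CCN2C)c1OCOC
F5 | step 3 | 2-{2,4-bis(methoxymethoxy)-3-(3-methylbut-2-en-1-yl)-6-[(triisopropylsilyl)oxy]phenyl}-1,3-dimethylimidazolidine | CN1CCN(C)C1c1c(O[Si](C(C)C)(C(C)C)C(C)C)cc(OCOC)c(CC=C(C)C)c1OCOC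
F6 | step 3 | 2,4-bis(methoxymethoxy)-3-(3-methylbut-2-en-1-yl)-6-[(triisopropylsilyl)oxy]benzaldehyde | O=Cc1c(O[Si](C(C)C)(C(C)C)C(C)C)cc(OCOC)c(CC=C(C)C)c1OCOC
F7 | step 10 | (3R)-3-[2-methoxy-3-(3-methylbut-2-en-1-yl)-4-(trimethylsilyloxy)phenyl]-6-(3-methylbut-2-en-1-yl)-3,5,7-tris(trimethylsilyloxy)-2,3-dihydro-4H-chromen-4-one | COc1c([C@@]2(O[Si](C)(C)C)COc3cc(O[Si](C)(C)C)c(CC=C(C)C)c(O[Si](C)(C)C)c3C2=O)ccc(O[Si](C)(C)C)c1CC=C(C)C
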